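**Retrosynthetic overview**
The strategy rests on the trisubstituted enol ether O–CH=C(CH2OH)(aryl) that joins the two halves. Its ether oxygen is cis to the CH2OH carbon and its vinyl hydrogen is cis to the 2-hydroxy-4-methylphenyl ring. That pattern results from adding H and aryl to one face of an alkyne carrying the encecalol oxygen at one end and the CH2O carbon at the other. Alkoxymethylene carbonyl precursors are avoided because they are expected to relax to the opposite geometry.
Disconnections, in order: the two O–Si bonds; the vinyl C–aryl bond (Suzuki–Miyaura) together with the vinyl C–H bond (hydroboration), back to an alkoxyalkyne and silylated 2-iodo-5-methylphenol; the alkyne–CH2O bond (formaldehyde); the O–C(sp) bond ((S)-encecalol plus trichloroethylene).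
(S)-Encecalol comes from encecalin by asymmetric transfer hydrogenation, and encecalin from the 6-bromochromene and a Weinreb amide.
Ring order: both benzene rings are bought. The pyran ring of the chromene is the only ring made, closed in step 1 by oxa-6π electrocyclisation, and no ring forms afterwards.

Key step: step 8

Assumption: paraformaldehyde is counted as its monomer CH2O; the (S) descriptor follows from O > aryl > CH3 > H at the carbinol carbon and stays the same in every O-derivative used.

Step 1
Reactants: 1 4-bromo-3-methoxyphenol; 2 3-methylbut-2-enal
Product: 4 6-bromo-7-methoxy-2,2-dimethyl-2H-chromene, via vinyl ortho-quinone methide 3 (not isolated)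
Conditions: PhB(OH)2 (1.1 equiv), AcOH, toluene, reflux, Dean–Stark
Reagents that add atoms: none
Why: Phenylboronic acid templates the ortho-selective condensation of phenol and enal, loss of water gives 3, and oxa-6π electrocyclisation closes the pyran ring at the open ortho carbon para to OMe rather than at the carbon between OH and OMe (boronic acid-mediated phenol–enal chromene annulation).

Step 2
Reactants: 4 6-bromo-7-methoxy-2,2-dimethyl-2H-chromene; 5 N-methoxy-N-methylacetamide
Product: 7 encecalin (6-acetyl-7-methoxy-2,2-dimethyl-2H-chromene), via 6-lithiochromene 6 (not isolated)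
Conditions: n-BuLi (1.05 equiv), THF, −78 °C; 5 (1.3 equiv), −78 → 0 °C; then H2O
Reagents that add atoms: n-BuLi, [Li]CCCC (lithium stays in 6 only)
Why: Bromine–lithium exchange outruns any attack on the chromene at −78 °C, the ortho-methoxy group stabilises 6, and the Weinreb ketone synthesis stops at the ketone.

Step 3
Reactants: 7 encecalin
Product: 8 (S)-encecalol, (1S)-1-(7-methoxy-2,2-dimethyl-2H-chromen-6-yl)ethanol
Conditions: RuCl[(S,S)-TsDPEN](p-cymene) (1 mol %), HCO2Na (5 equiv), H2O/DMF, 40 °C; neutral work-up
Reagents that add atoms: none
Why: In this Noyori-type asymmetric transfer hydrogenation the (S,S)-TsDPEN ruthenium hydride passes hydride and proton to the Re face of the aryl methyl ketone through the six-membered outer-sphere transition state ordered by the arene CH/π contact, which sets the (S) centre, while formate makes the reduction irreversible for this electron-rich ketone, the slightly basic medium spares the ionisable benzylic alcohol and the chromene alkene is left alone.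

Step 4
Reactants: 8 (S)-encecalol; 9 trichloroethylene
Product: 11 (E)-1,2-dichlorovinyl ether of (S)-encecalol, via potassium alkoxide 10 (not isolated)
Conditions: KH (1.3 equiv), THF, 0 °C → rt; 9 (1.1 equiv), −50 °C → rt; cold H2O; Et3N-deactivated SiO2
Reagents that add atoms: KH, [H-].[K+] (potassium stays in 10 only)
Why: The alkoxide dehydrochlorinates trichloroethylene and then adds anti to the dichloroacetylene so formed (nucleophilic addition–protonation, the standard entry to 1,2-dichlorovinyl ethers of secondary alcohols), so only the O–H bond of 8 is exchanged and the stereocentre is retained.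

Step 5
Reactants: 11 (E)-1,2-dichlorovinyl ether of (S)-encecalol; 12 formaldehyde (used as dry paraformaldehyde)
Product: 15 3-[(1S)-1-(7-methoxy-2,2-dimethyl-2H-chromen-6-yl)ethoxy]prop-2-yn-1-ol, via chloroalkynyl ether 13 (not isolated), via lithium alkoxyacetylide 14 (not isolated)
Conditions: n-BuLi (2.3 equiv), THF, −78 → −40 °C; (CH2O)n (4 equiv), −40 → 15 °C; cold H2O; crude product kept cold and used at once
Reagents that add atoms: n-BuLi, [Li]CCCC (lithium stays in 14 only)
Why: Deprotonation of the vinyl C–H and loss of LiCl give 13, chlorine–lithium exchange with the second equivalent gives 14, and its 1,2-addition to formaldehyde is ordinary acetylide hydroxymethylation, all under cold basic conditions that suit a heat- and acid-labile alkynyl ether.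

Step 6
Reactants: 15 3-[(1S)-1-(7-methoxy-2,2-dimethyl-2H-chromen-6-yl)ethoxy]prop-2-yn-1-ol
Product: 16 tert-butyldimethylsilyl ether of 15
Conditions: TBSCl (1.2 equiv), imidazole (2.5 equiv), DMF, 0 °C; short Et3N-deactivated SiO2 plug, stored cold
Reagents that add atoms: TBSCl, CC(C)(C)[Si](C)(C)Cl
Why: This is imidazole-promoted silylation of a primary alcohol, and the excess imidazole keeps the medium basic so that hydration or Meyer–Schuster rearrangement of the alkoxypropargyl alcohol has no acid to start it.

Step 7
Reactants: 17 2-iodo-5-methylphenol
Product: 18 tert-butyl(2-iodo-5-methylphenoxy)dimethylsilane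
Conditions: TBSCl (1.2 equiv), imidazole (2.5 equiv), DMF, rt
Reagents that add atoms: TBSCl, CC(C)(C)[Si](C)(C)Cl
Why: Standard phenol silylation masks the acidic OH, which would otherwise consume B–H and could later attack the enol ether.

Step 8
Reactants: 16 tert-butyldimethylsilyl ether of 15; 18 tert-butyl(2-iodo-5-methylphenoxy)dimethylsilane
Product: 20 bis-silyl ether of the target with (S) centre and (Z)-enol ether, via beta-boryl enol ether 19 (not isolated)
Conditions: HBpin (1.1 equiv), Cy2BH (10 mol %), THF, 0 → 20 °C until 16 is consumed; then 18 (1.1 equiv), Pd(OAc)2 (4 mol %), SPhos (8 mol %), degassed aq. K3PO4 (3 equiv), 40 °C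
Reagents that add atoms: pinacolborane, B1OC(C)(C)C(C)(C)O1 (the boryl group stays in 19 only; its hydrogen stays in 20)
Why: Cy2BH adds its B–H bond across the alkyne of 16 through a concerted four-centre transition state and the alkenyl group is then handed to HBpin by boron-to-boron exchange that regenerates Cy2BH, so 19 carries the new vinyl hydrogen and boron on the same side (borane-catalysed syn-hydroboration; 1-alkoxyalkynes are known to take boron at the carbon beta to oxygen). The substrate secures this regiochemistry: lone-pair donation from the ether oxygen makes the carbon bearing CH2OTBS the nucleophilic end that meets the empty boron orbital and stabilises positive charge at the oxygen-bearing carbon that receives hydride, and the inductively withdrawing silyloxymethyl group biases the addition the same way. Oxidative addition of 18 to zerovalent palladium, phosphate-assisted transmetalation with retention at the alkenyl carbon and reductive elimination (Suzuki–Miyaura coupling, the closest known case being beta-alkoxyalkenylboron reagents with ortho-substituted iodoarenes) then place the cresol ring where boron stood, cis to the vinyl hydrogen, so the ether oxygen and the CH2O carbon end up cis, which is the Z geometry of the target. No ring closes and no sp3 stereocentre is created; the alkene geometry is fixed by mechanism (syn addition, then retention), and the (S)-carbinol centre is a spectator because neither its C–O nor its C–H bond is touched under neutral and then mildly basic conditions. Chemoselectivity for the triple bond over the chromene C3–C4 alkene rests on the much higher reactivity of the electron-rich alkyne towards a single equivalent of B–H than that of a cis-styrenyl alkene shielded by the neighbouring gem-dimethyl carbon. The hydroboration must be complete at or below 20 °C before the flask is warmed, since benzylic alkynyl ethers are prone to [3,3] shift and retro-ene cleavage on heating whereas the enol ether 19 is not.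

Step 9
Reactants: 20 bis-silyl ether of the target
Product: 21 target, 2-[(Z)-3-hydroxy-1-{(1S)-1-(7-methoxy-2,2-dimethyl-2H-chromen-6-yl)ethoxy}prop-1-en-2-yl]-5-methylphenol
Conditions: TBAF (2.5 equiv), AcOH (2.5 equiv), THF, 0 °C → rt; pH 7–8 phosphate work-up; Et3N-deactivated SiO2
Reagents that add atoms: none
Why: Fluoride-induced Si–O cleavage removes the aryl and the allylic silyl group, and the near-neutral acetate buffer and acid-free isolation prevent both ionisation of the benzylic ether and acid-triggered attack of the freed phenol on the enol ether carbon with loss of encecalol.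

**Compound list**
1 | 4-bromo-3-methoxyphenol | COc1cc(O)ccc1Br | starting material
2 | 3-methylbut-2-enal (prenal) | CC(C)=CC=O | starting material
3 | (6Z)-4-bromo-3-methoxy-6-(3-methylbut-2-en-1-ylidene)cyclohexa-2,4-dien-1-one (vinyl ortho-quinone methide) | O=C1C=C(OC)C(Br)=C/C1=C/C=C(C)C | intermediate
4 | 6-bromo-7-methoxy-2,2-dimethyl-2H-chromene | COc1cc2c(cc1Br)C=CC(C)(C)O2 | intermediate
5 | N-methoxy-N-methylacetamide | CC(=O)N(C)OC | starting material
6 | 6-lithio-7-methoxy-2,2-dimethyl-2H-chromene | COc1cc2c(cc1[Li])C=CC(C)(C)O2 | intermediate
7 | encecalin (6-acetyl-7-methoxy-2,2-dimethyl-2H-chromene) | COc1cc2c(cc1C(C)=O)C=CC(C)(C)O2 | intermediate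
8 | (S)-encecalol | COc1cc2c(cc1[C@H](C)O)C=CC(C)(C)O2 | intermediate
9 | trichloroethylene | ClC=C(Cl)Cl | starting material
10 | potassium alkoxide of (S)-encecalol | COc1cc2c(cc1[C@H](C)[O-])C=CC(C)(C)O2.[K+] | intermediate
11 | 6-[(1S)-1-{[(E)-1,2-dichloroethenyl]oxy}ethyl]-7-methoxy-2,2-dimethyl-2H-chromene | COc1cc2c(cc1[C@H](C)O/C(Cl)=C\Cl)C=CC(C)(C)O2 | intermediate
12 | formaldehyde (as paraformaldehyde) | C=O | starting material
13 | 6-[(1S)-1-(chloroethynyloxy)ethyl]-7-methoxy-2,2-dimethyl-2H-chromene | COc1cc2c(cc1[C@H](C)OC#CCl)C=CC(C)(C)O2 | intermediate
14 | lithium acetylide of the (S)-encecalyl ethynyl ether | COc1cc2c(cc1[C@H](C)OC#C[Li])C=CC(C)(C)O2 | intermediate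
15 | 3-[(1S)-1-(7-methoxy-2,2-dimethyl-2H-chromen-6-yl)ethoxy]prop-2-yn-1-ol | COc1cc2c(cc1[C@H](C)OC#CCO)C=CC(C)(C)O2 | intermediate
16 | tert-butyldimethylsilyl ether of 15 | COc1cc2c(cc1[C@H](C)OC#CCO[Si](C)(C)C(C)(C)C)C=CC(C)(C)O2 | intermediate
17 | 2-iodo-5-methylphenol | Cc1ccc(I)c(O)c1 | starting material
18 | tert-butyl(2-iodo-5-methylphenoxy)dimethylsilane | Cc1ccc(I)c(O[Si](C)(C)C(C)(C)C)c1 | intermediate
19 | pinacol (Z)-alkenylboronate: boron on the carbon bearing CH2OTBS and cis to the vinyl H; (S)-encecalyloxy cis to CH2OTBS | COc1cc2c(cc1[C@H](C)O/C=C(\CO[Si](C)(C)C(C)(C)C)B3OC(C)(C)C(C)(C)O3)C=CC(C)(C)O2 | intermediate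
20 | bis(tert-butyldimethylsilyl) ether of the target, (S) centre, (Z)-enol ether | COc1cc2c(cc1[C@H](C)O/C=C(\CO[Si](C)(C)C(C)(C)C)c1ccc(C)cc1O[Si](C)(C)C(C)(C)C)C=CC(C)(C)O2 | intermediate
21 | CNP0279099.1, 2-[(Z)-3-hydroxy-1-{(1S)-1-(7-methoxy-2,2-dimethyl-2H-chromen-6-yl)ethoxy}prop-1-en-2-yl]-5-methylphenol | COc1cc2c(cc1[C@H](C)O/C=C(\CO)c1ccc(C)cc1O)C=CC(C)(C)O2 | target

**Step count and risks**
Total step count: 9. Longest linear sequence: 8 (steps 1–6, 8 and 9; step 7 is the side branch).

Steps most likely to fail:

1. Step 8.
   - Risk: Transfer of the alkenyl group from the dicyclohexylboryl unit to HBpin may be slow for an internal, alpha-branched alkenyl group. Unreacted alkynyl ether would then be lost by sigmatropic shift once the flask is warmed. Transmetalation of the hindered boronate to an ortho-substituted arylpalladium species may also lag behind protodeboronation, and the aryl silyl ether may be partly cleaved by the aqueous base (harmless, since step 9 removes it anyway).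
   - Fallback: Boron is replaced by zirconium and zinc, with no water, base or heat. Setting out from 16, stoichiometric Cp2ZrHCl in THF at 20 °C should add H and Zr syn, with the metal on the carbon beta to oxygen, to give the alkenylzirconocene chloride F1. Dry ZnCl2 in THF should pass the alkenyl group on with retention to the alkenylzinc chloride F2. Negishi coupling of F2 with 18 under Pd(PPh3)4 at 20 °C comes back to the route at 20.

2. Step 5.
   - Risk: Paraformaldehyde may depolymerise too slowly at the low temperature the alkynyl ether demands, so the acetylide is merely protonated on quench. The free alkoxypropargyl alcohol may also be lost by hydration or rearrangement during isolation.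
   - Fallback: The C1 unit is brought in already silylated, by alkylation instead of carbonyl addition. Setting out from the lithium alkoxyacetylide 14 (made from 11 as in step 5), commercially available (triisopropylsiloxy)methyl chloride, ClCH2OSi(i-Pr)3, is added at −78 → 0 °C. This acetylide alkylation by an alpha-chloro ether should give the triisopropylsilyl ether F3 directly and skips step 6. F3 takes the place of 16 in step 8 and passes through the boronate F4 to the mixed bis-silyl ether F5. The fluoride treatment of step 9 then comes back to the route at 21.

3. Step 3.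
   - Risk: Facial selectivity may be poor, because the ortho-methoxy group disturbs the arene contact that orders the transition state. Turnover may be slow with this electron-rich ketone.
   - Fallback: Resolution replaces asymmetric catalysis. Setting out from 7, NaBH4 in EtOH at 0 °C should give racemic encecalol F6. Immobilised lipase B from Candida antarctica with vinyl acetate in MTBE at 30 °C should acetylate the (R)-enantiomer, the fast-reacting one for 1-arylethanols, to (R)-encecalol acetate F7 and leave the (S)-alcohol untouched. Separation on Et3N-deactivated silica comes back to the route at 8.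

**Further compounds**
F1 | step 8 | alkenylzirconocene chloride, Zr on the carbon bearing CH2OTBS and cis to the vinyl H (cyclopentadienyl rings written sigma-bound) | COc1cc2c(cc1[C@H](C)O/C=C(\CO[Si](C)(C)C(C)(C)C)[Zr](Cl)(C1C=CC=C1)C1C=CC=C1)C=CC(C)(C)O2
F2 | step 8 | alkenylzinc chloride of the same geometry | COc1cc2c(cc1[C@H](C)O/C=C(\CO[Si](C)(C)C(C)(C)C)[Zn]Cl)C=CC(C)(C)O2
F3 | step 5 | triisopropylsilyl analogue of 16 | COc1cc2c(cc1[C@H](C)OC#CCO[Si](C(C)C)(C(C)C)C(C)C)C=CC(C)(C)O2
F4 | step 5 | triisopropylsilyl analogue of boronate 19 | COc1cc2c(cc1[C@H](C)O/C=C(\CO[Si](C(C)C)(C(C)C)C(C)C)B3OC(C)(C)C(C)(C)O3)C=CC(C)(C)O2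
F5 | step 5 | mixed bis-silyl ether (allylic OTIPS, aryl OTBS) of the target | COc1cc2c(cc1[C@H](C)O/C=C(\CO[Si](C(C)C)(C(C)C)C(C)C)c1ccc(C)cc1O[Si](C)(C)C(C)(C)C)C=CC(C)(C)O2
F6 | step 3 | racemic encecalol | COc1cc2c(cc1C(C)O)C=CC(C)(C)O2
F7 | step 3 | (R)-encecalol acetate | COc1cc2c(cc1[C@@H](C)OC(C)=O)C=CC(C)(C)O2
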